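**Assumption:** atom labels C1–C15 follow germacranolide numbering of the target (lactone C12 closed on O6, ester on O8, oxirane C1–C10, CH2OH = C14, CH3 = C15). The target is then (1R,3S,4Z,6R,7R,8R,10S) with a (2S)-2-methylbutanoate.

## Retrosynthetic overview

1. Target ⇐ C14 desilylation ⇐ CBS reduction of a macrocyclic C3 enone ⇐ Nozaki–Hiyama–Kishi closure of the ten-membered ring at C3–C4 (Z-alkenyl iodide + aldehyde).
2. Oxirane ⇐ Sharpless epoxidation of the acyclic C14 allylic alcohol (reagent control); C8 ester ⇐ (S)-2-methylbutanoic acid.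
3. C7–C8 bond, C7 and C8 stereocentres and the α-methylene lactone ⇐ new open-transition-state SE2′ coupling of a 3-(trimethylsilylmethyl)butenolide (fragment A) with a β,γ-unsaturated aldehyde (fragment B).
4. Fragment A ⇐ ring-closing metathesis of an acrylate of (3S,4Z)-5-iodohexa-1,4-dien-3-ol ⇐ Stork–Zhao iodo-olefination of (S)-glyceraldehyde acetonide; fragment B ⇐ Still–Gennari (Z)-olefination.
5. Ring order: butenolide, then oxirane, then ten-membered carbocycle.

## Route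

Step 1
Reactants: 1 (R)-solketal, [(4R)-2,2-dimethyl-1,3-dioxolan-4-yl]methanol
Product: 2 (4S)-2,2-dimethyl-1,3-dioxolane-4-carbaldehyde
Conditions: Dess–Martin periodinane (DMP), pyridine, CH2Cl2, 0 °C → rt; used crude
Reagents that add atoms: none
Why: Dess–Martin oxidation stops at the aldehyde under buffered, non-epimerising conditions, so the chiral-pool stereocentre (future C6) is carried over unchanged.

Step 2
Reactants: 2 (4S)-2,2-dimethyl-1,3-dioxolane-4-carbaldehyde; 3 ethyltriphenylphosphonium iodide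
Product: 7 (4R)-4-[(1Z)-2-iodoprop-1-en-1-yl]-2,2-dimethyl-1,3-dioxolane, via ethylidene(triphenyl)phosphorane 4 (not isolated), via (1-iodoethyl)triphenylphosphonium iodide 5 (not isolated), via (1-iodoethylidene)triphenylphosphorane 6 (not isolated)
Conditions: n-BuLi, THF, rt; I2, −78 °C; NaN(SiMe3)2, −20 °C; then 2, −78 °C → rt
Reagents that add atoms: iodine, II
Why: Stork–Zhao-type Wittig olefination with the α-iodo ylide gives the (Z)-2-iodoalkene (carbon chain cis to iodine) under kinetic control, fixing the future C4=C5 geometry, and the α-alkoxy stereocentre is not deprotonated at −78 °C.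

Step 3
Reactants: 7 (4R)-4-[(1Z)-2-iodoprop-1-en-1-yl]-2,2-dimethyl-1,3-dioxolane
Product: 8 (2R,3Z)-4-iodopent-3-ene-1,2-diol
Conditions: AcOH/H2O (4:1), 40 °C
Reagents that add atoms: none
Why: Acid-catalysed acetal hydrolysis releases the diol, and the alkenyl iodide is inert to aqueous acetic acid.

Step 4
Reactants: 8 (2R,3Z)-4-iodopent-3-ene-1,2-diol
Product: 10 (2R)-2-[(1Z)-2-iodoprop-1-en-1-yl]oxirane, via primary monotosylate 9 (not isolated)
Conditions: NaH, 1-(p-toluenesulfonyl)imidazole, THF, 0 °C → rt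
Reagents that add atoms: none
Why: The primary alkoxide is sulfonylated selectively and the secondary alkoxide closes the ring by intramolecular Williamson (SN2) displacement at CH2, so the stereocentre is untouched.

Step 5
Reactants: 10 (2R)-2-[(1Z)-2-iodoprop-1-en-1-yl]oxirane
Product: 11 (3S,4Z)-5-iodohexa-1,4-dien-3-ol
Conditions: Me3SI, n-BuLi (ylide pre-formed), THF, −10 °C → rt
Reagents that add atoms: trimethylsulfonium iodide, C[S+](C)C.[I-]
Why: The Corey–Chaykovsky ylide opens the epoxide at the unhindered CH2 and the resulting sulfonium salt eliminates Me2S, giving the one-carbon-homologated allylic alcohol with the C–O stereocentre retained.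

Step 6
Reactants: 12 ethyl 2-[(trimethylsilyl)methyl]prop-2-enoate
Product: 13 2-[(trimethylsilyl)methyl]prop-2-enoic acid
Conditions: NaOH, MeOH/H2O, rt; then aq. HCl to pH 3, 0 °C
Reagents that add atoms: sodium hydroxide, [Na+].[OH-]
Why: Ester saponification proceeds without touching the allylsilane, which tolerates base and brief cold dilute acid.

Step 7
Reactants: 11 (3S,4Z)-5-iodohexa-1,4-dien-3-ol; 13 2-[(trimethylsilyl)methyl]prop-2-enoic acid
Product: 14 (3S,4Z)-5-iodohexa-1,4-dien-3-yl 2-[(trimethylsilyl)methyl]prop-2-enoate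
Conditions: N,N′-dicyclohexylcarbodiimide (DCC), 4-(dimethylamino)pyridine (cat.), CH2Cl2, 0 °C → rt
Reagents that add atoms: none
Why: Steglich esterification acylates the secondary allylic alcohol under neutral conditions with retention at the carbinol carbon.

Step 8
Reactants: 14 (3S,4Z)-5-iodohexa-1,4-dien-3-yl 2-[(trimethylsilyl)methyl]prop-2-enoate
Product: 15 (5S)-5-[(1Z)-2-iodoprop-1-en-1-yl]-3-[(trimethylsilyl)methyl]furan-2(5H)-one (fragment A)
Conditions: second-generation Grubbs catalyst RuCl2(=CHPh)(H2IMes)(PCy3) (10 mol%), toluene, 80 °C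
Reagents that add atoms: none
Why: In this ring-closing metathesis the ruthenium carbene loads on the monosubstituted vinyl group and closes onto the 1,1-disubstituted acrylate to form the butenolide, while the trisubstituted iodoalkene and the allylsilane are spectators.

Step 9
Reactants: 16 methyl 2-[bis(2,2,2-trifluoroethoxy)phosphoryl]acetate; 17 tert-butyl(2-iodoethoxy)dimethylsilane
Product: 18 methyl 2-[bis(2,2,2-trifluoroethoxy)phosphoryl]-4-[(tert-butyldimethylsilyl)oxy]butanoate (racemic)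
Conditions: NaH, DMF, 0 → 50 °C
Reagents that add atoms: none
Why: The stabilised phosphonoacetate anion is mono-alkylated by the primary iodide in an SN2 reaction.

Step 10
Reactants: 19 3-[(4-methoxybenzyl)oxy]propan-1-ol
Product: 20 3-[(4-methoxybenzyl)oxy]propanal
Conditions: DMP, pyridine, CH2Cl2, 0 °C → rt
Reagents that add atoms: none
Why: Dess–Martin oxidation gives the β-alkoxy aldehyde without β-elimination.

Step 11
Reactants: 18 methyl 2-[bis(2,2,2-trifluoroethoxy)phosphoryl]-4-[(tert-butyldimethylsilyl)oxy]butanoate; 20 3-[(4-methoxybenzyl)oxy]propanal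
Product: 21 methyl (2Z)-2-{2-[(tert-butyldimethylsilyl)oxy]ethyl}-5-[(4-methoxybenzyl)oxy]pent-2-enoate
Conditions: KN(SiMe3)2, 18-crown-6, THF, −78 °C
Reagents that add atoms: none
Why: In this Still–Gennari olefination the electron-poor trifluoroethyl phosphonate collapses under kinetic control to the (Z)-trisubstituted enoate, placing the ester carbon (C14) cis to the C2 chain as the later trans-oxirane requires.

Step 12
Reactants: 21 methyl (2Z)-2-{2-[(tert-butyldimethylsilyl)oxy]ethyl}-5-[(4-methoxybenzyl)oxy]pent-2-enoate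
Product: 22 (2Z)-2-{2-[(tert-butyldimethylsilyl)oxy]ethyl}-5-[(4-methoxybenzyl)oxy]pent-2-en-1-ol
Conditions: i-Bu2AlH, CH2Cl2, −78 °C; aq. potassium sodium tartrate
Reagents that add atoms: none
Why: The aluminium hydride reduces the enoate 1,2 to the allylic alcohol without changing the alkene geometry.

Step 13
Reactants: 22 (2Z)-2-{2-[(tert-butyldimethylsilyl)oxy]ethyl}-5-[(4-methoxybenzyl)oxy]pent-2-en-1-ol
Product: 23 tert-butyl{[(2Z)-2-{2-[(tert-butyldimethylsilyl)oxy]ethyl}-5-[(4-methoxybenzyl)oxy]pent-2-en-1-yl]oxy}diphenylsilane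
Conditions: t-BuPh2SiCl, imidazole, DMF, rt
Reagents that add atoms: tert-butyl(chloro)diphenylsilane, CC(C)(C)[Si](Cl)(c1ccccc1)c1ccccc1
Why: Standard silylation of the primary allylic alcohol gives a Lewis-acid-stable C14 protecting group.

Step 14
Reactants: 23 tert-butyl{[(2Z)-2-{2-[(tert-butyldimethylsilyl)oxy]ethyl}-5-[(4-methoxybenzyl)oxy]pent-2-en-1-yl]oxy}diphenylsilane
Product: 24 (3Z)-3-{[(tert-butyldiphenylsilyl)oxy]methyl}-6-[(4-methoxybenzyl)oxy]hex-3-en-1-ol
Conditions: pyridinium p-toluenesulfonate (cat.), EtOH, 40 °C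
Reagents that add atoms: none
Why: Acid-catalysed ethanolysis cleaves the unhindered primary tert-butyldimethylsilyl ether much faster than the bulky tert-butyldiphenylsilyl ether, and the benzyl-type ether is unaffected.

Step 15
Reactants: 24 (3Z)-3-{[(tert-butyldiphenylsilyl)oxy]methyl}-6-[(4-methoxybenzyl)oxy]hex-3-en-1-ol
Product: 25 (3Z)-3-{[(tert-butyldiphenylsilyl)oxy]methyl}-6-[(4-methoxybenzyl)oxy]hex-3-enal (fragment B)
Conditions: DMP, pyridine, CH2Cl2, 0 °C; used at once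
Reagents that add atoms: none
Why: Buffered Dess–Martin oxidation gives the β,γ-unsaturated aldehyde without moving the double bond into conjugation.

Step 16
Reactants: 15 (5S)-5-[(1Z)-2-iodoprop-1-en-1-yl]-3-[(trimethylsilyl)methyl]furan-2(5H)-one; 25 (3Z)-3-{[(tert-butyldiphenylsilyl)oxy]methyl}-6-[(4-methoxybenzyl)oxy]hex-3-enal
Product: 26 (4R,5S)-4-[(1R,3Z)-3-{[(tert-butyldiphenylsilyl)oxy]methyl}-1-hydroxy-6-[(4-methoxybenzyl)oxy]hex-3-en-1-yl]-5-[(1Z)-2-iodoprop-1-en-1-yl]-3-methylideneoxolan-2-one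
Conditions: BF3·OEt2 (1.5 equiv), CH2Cl2, −78 → −45 °C; aq. NaHCO3
Reagents that add atoms: none
Why: Proposed new method: a BF3-promoted SE2′ allylation in which the ring carbon C4 of the 3-(silylmethyl)butenolide (γ to silicon) attacks the BF3-bound aldehyde anti to the C5 alkenyl group (giving the 4,5-trans lactone, C7) through an open antiperiplanar transition state with the ring carbon C5 gauche to the aldehyde hydrogen (giving the syn, 8R carbinol), after which the β-silyl cation loses Me3SiF to unveil the exo-methylene; the closest known reactions are the Hosomi–Sakurai addition of 2-(silylmethyl)acrylates to aldehydes and the BF3-mediated syn-selective addition of crotylsilanes and crotylstannanes, whereas a ring-embedded γ-substituted 3-(silylmethyl)butenolide donor has not been used and the closed-transition-state Zn or Cr Barbier reaction of the corresponding bromide gives the opposite C8 epimer.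

Step 17
Reactants: 26 (the C8 alcohol from step 16); 27 (S)-2-methylbutanoic acid
Product: 28 (4R,5S)-4-[(1R,3Z)-3-{[(tert-butyldiphenylsilyl)oxy]methyl}-6-[(4-methoxybenzyl)oxy]-1-{[(2S)-2-methylbutanoyl]oxy}hex-3-en-1-yl]-5-[(1Z)-2-iodoprop-1-en-1-yl]-3-methylideneoxolan-2-one
Conditions: DCC, 4-(dimethylamino)pyridine (cat.), CH2Cl2, 0 °C → rt
Reagents that add atoms: none
Why: Steglich esterification acylates the secondary C8 alcohol with retention, and carbodiimide activation avoids a ketene pathway so the acid α-stereocentre is preserved.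

Step 18
Reactants: 28 (the C8 ester with C14 silyl ether)
Product: 29 (4R,5S)-4-[(1R,3Z)-3-(hydroxymethyl)-6-[(4-methoxybenzyl)oxy]-1-{[(2S)-2-methylbutanoyl]oxy}hex-3-en-1-yl]-5-[(1Z)-2-iodoprop-1-en-1-yl]-3-methylideneoxolan-2-one
Conditions: HF·pyridine, pyridine, THF, 0 °C → rt
Reagents that add atoms: none
Why: Buffered fluoride cleaves the Si–O bond, while the ester, the lactone, the alkenyl iodide and the benzyl-type ether are stable.

Step 19
Reactants: 29 (the C14 allylic alcohol)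
Product: 30 (4R,5S)-4-[(1R)-2-[(2S,3R)-2-(hydroxymethyl)-3-{2-[(4-methoxybenzyl)oxy]ethyl}oxiran-2-yl]-1-{[(2S)-2-methylbutanoyl]oxy}ethyl]-5-[(1Z)-2-iodoprop-1-en-1-yl]-3-methylideneoxolan-2-one
Conditions: Ti(Oi-Pr)4 (cat.), diethyl L-(+)-tartrate (cat.), t-BuOOH, 4 Å MS, CH2Cl2, −20 °C
Reagents that add atoms: tert-butyl hydroperoxide, CC(C)(C)OO
Why: Katsuki–Sharpless epoxidation is directed by the only allylic alcohol present, and the L-tartrate catalyst delivers oxygen to the face that turns geraniol into its (2S,3S)-epoxide, which here gives the (1R,10S)-oxirane by reagent control.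

Step 20
Reactants: 30 (the epoxy alcohol)
Product: 31 (4R,5S)-4-[(1R)-2-[(2S,3R)-3-{2-[(4-methoxybenzyl)oxy]ethyl}-2-{[(triethylsilyl)oxy]methyl}oxiran-2-yl]-1-{[(2S)-2-methylbutanoyl]oxy}ethyl]-5-[(1Z)-2-iodoprop-1-en-1-yl]-3-methylideneoxolan-2-one
Conditions: Et3SiCl, imidazole, CH2Cl2, 0 °C
Reagents that add atoms: chlorotriethylsilane, CC[Si](Cl)(CC)CC
Why: Silylation of the primary epoxy alcohol under mild base avoids Payne rearrangement and gives a group that is removable at the end under near-neutral conditions.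

Step 21
Reactants: 31 (the C14 triethylsilyl ether)
Product: 32 (4R,5S)-4-[(1R)-2-[(2S,3R)-3-(2-hydroxyethyl)-2-{[(triethylsilyl)oxy]methyl}oxiran-2-yl]-1-{[(2S)-2-methylbutanoyl]oxy}ethyl]-5-[(1Z)-2-iodoprop-1-en-1-yl]-3-methylideneoxolan-2-one
Conditions: 2,3-dichloro-5,6-dicyano-1,4-benzoquinone (DDQ), CH2Cl2/pH 7 phosphate buffer, 0 °C
Reagents that add atoms: none
Why: Oxidative cleavage of the electron-rich 4-methoxybenzyl ether by single-electron transfer frees the C3 alcohol, and the buffer keeps the oxirane from acid-promoted opening.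

Step 22
Reactants: 32 (the C3 primary alcohol)
Product: 33 (4R,5S)-5-[(1Z)-2-iodoprop-1-en-1-yl]-3-methylidene-4-[(1R)-1-{[(2S)-2-methylbutanoyl]oxy}-2-[(2S,3R)-3-(2-oxoethyl)-2-{[(triethylsilyl)oxy]methyl}oxiran-2-yl]ethyl]oxolan-2-one
Conditions: DMP, pyridine, CH2Cl2, 0 °C; used at once
Reagents that add atoms: none
Why: Buffered Dess–Martin oxidation gives the β,γ-epoxy aldehyde without base-induced epoxide elimination.

Step 23
Reactants: 33 (the iodo aldehyde)
Product: 34 (1R,4Z,6R,7R,8R,10S)-1,10-epoxy-3-hydroxy-8-{[(2S)-2-methylbutanoyl]oxy}-14-[(triethylsilyl)oxy]germacra-4,11(13)-dien-12,6-olide (both C3 epimers)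
Conditions: CrCl2 (10 equiv), NiCl2 (cat.), degassed DMSO/THF, rt, 2 mM, slow addition; aqueous work-up
Reagents that add atoms: none
Why: In this Nozaki–Hiyama–Kishi reaction the alkenyl iodide adds oxidatively to zerovalent nickel and is passed to trivalent chromium, and the alkenylchromium adds only to the aldehyde with retention of the Z geometry to close the ten-membered ring at high dilution; C3 is deliberately left uncontrolled because it is erased in step 24 and set in step 25.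

Step 24
Reactants: 34 (the macrocyclic allylic alcohols)
Product: 35 (1R,4Z,6R,7R,8R,10S)-1,10-epoxy-8-{[(2S)-2-methylbutanoyl]oxy}-3-oxo-14-[(triethylsilyl)oxy]germacra-4,11(13)-dien-12,6-olide
Conditions: DMP, pyridine, CH2Cl2, 0 °C
Reagents that add atoms: none
Why: Dess–Martin oxidation converges both C3 epimers onto one enone under buffered conditions that spare the β,γ-oxirane.

Step 25
Reactants: 35 (the macrocyclic enone)
Product: 36 (1R,3S,4Z,6R,7R,8R,10S)-1,10-epoxy-3-hydroxy-8-{[(2S)-2-methylbutanoyl]oxy}-14-[(triethylsilyl)oxy]germacra-4,11(13)-dien-12,6-olide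
Conditions: (R)-1-methyl-3,3-diphenyltetrahydro-1H,3H-pyrrolo[1,2-c][1,3,2]oxazaborole (0.5 equiv), catecholborane, toluene, −78 °C
Reagents that add atoms: none
Why: In this Corey–Bakshi–Shibata reduction the (R)-oxazaborolidine treats the α-methyl alkenyl arm (C4) as the large group and delivers hydride to the Re face of the C3 ketone, giving the (3S)-alcohol by reagent control, while the enoate, the esters and the oxirane are not reduced by catecholborane at −78 °C.

Step 26
Reactants: 36 (the C14 triethylsilyl ether)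
Product: 37 (1R,3S,4Z,6R,7R,8R,10S)-1,10-epoxy-3,14-dihydroxy-8-{[(2S)-2-methylbutanoyl]oxy}germacra-4,11(13)-dien-12,6-olide (target, CNP0356520.3)
Conditions: Et3N·3HF, MeCN, 0 °C → rt
Reagents that add atoms: none
Why: Near-neutral fluoride removes the primary triethylsilyl ether without acid-promoted attack of the C3 hydroxyl on the oxirane or base-promoted Payne rearrangement.

## Compound list

1 | [(4R)-2,2-dimethyl-1,3-dioxolan-4-yl]methanol, (R)-solketal | O1[C@@H](COC1(C)C)CO | starting material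
2 | (4S)-2,2-dimethyl-1,3-dioxolane-4-carbaldehyde | O1[C@@H](COC1(C)C)C=O | intermediate
3 | ethyltriphenylphosphonium iodide | CC[P+](c1ccccc1)(c1ccccc1)c1ccccc1.[I-] | starting material
4 | ethylidene(triphenyl)phosphorane | CC=P(c1ccccc1)(c1ccccc1)c1ccccc1 | intermediate
5 | (1-iodoethyl)triphenylphosphonium iodide | CC(I)[P+](c1ccccc1)(c1ccccc1)c1ccccc1.[I-] | intermediate
6 | (1-iodoethylidene)triphenylphosphorane | CC(I)=P(c1ccccc1)(c1ccccc1)c1ccccc1 | intermediate
7 | (4R)-4-[(1Z)-2-iodoprop-1-en-1-yl]-2,2-dimethyl-1,3-dioxolane | O1[C@@H](COC1(C)C)/C=C(/C)I | intermediate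
8 | (2R,3Z)-4-iodopent-3-ene-1,2-diol | O[C@@H](CO)/C=C(/C)I | intermediate
9 | (2R,3Z)-2-hydroxy-4-iodopent-3-en-1-yl 4-methylbenzenesulfonate | O[C@@H](COS(=O)(=O)c1ccc(C)cc1)/C=C(/C)I | intermediate
10 | (2R)-2-[(1Z)-2-iodoprop-1-en-1-yl]oxirane | O1[C@@H](C1)/C=C(/C)I | intermediate
11 | (3S,4Z)-5-iodohexa-1,4-dien-3-ol | O[C@@H](C=C)/C=C(/C)I | intermediate
12 | ethyl 2-[(trimethylsilyl)methyl]prop-2-enoate | CCOC(=O)C(=C)C[Si](C)(C)C | starting material
13 | 2-[(trimethylsilyl)methyl]prop-2-enoic acid | OC(=O)C(=C)C[Si](C)(C)C | intermediate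
14 | (3S,4Z)-5-iodohexa-1,4-dien-3-yl 2-[(trimethylsilyl)methyl]prop-2-enoate | C=C(C[Si](C)(C)C)C(=O)O[C@@H](C=C)/C=C(/C)I | intermediate
15 | (5S)-5-[(1Z)-2-iodoprop-1-en-1-yl]-3-[(trimethylsilyl)methyl]furan-2(5H)-one | O=C1O[C@@H](C=C1C[Si](C)(C)C)/C=C(/C)I | intermediate
16 | methyl 2-[bis(2,2,2-trifluoroethoxy)phosphoryl]acetate | COC(=O)CP(=O)(OCC(F)(F)F)OCC(F)(F)F | starting material
17 | tert-butyl(2-iodoethoxy)dimethylsilane | CC(C)(C)[Si](C)(C)OCCI | starting material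
18 | methyl 2-[bis(2,2,2-trifluoroethoxy)phosphoryl]-4-[(tert-butyldimethylsilyl)oxy]butanoate (racemic) | COC(=O)C(CCO[Si](C)(C)C(C)(C)C)P(=O)(OCC(F)(F)F)OCC(F)(F)F | intermediate
19 | 3-[(4-methoxybenzyl)oxy]propan-1-ol | COc1ccc(COCCCO)cc1 | starting material
20 | 3-[(4-methoxybenzyl)oxy]propanal | COc1ccc(COCCC=O)cc1 | intermediate
21 | methyl (2Z)-2-{2-[(tert-butyldimethylsilyl)oxy]ethyl}-5-[(4-methoxybenzyl)oxy]pent-2-enoate | COC(=O)/C(CCO[Si](C)(C)C(C)(C)C)=C\CCOCc1ccc(OC)cc1 | intermediate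
22 | (2Z)-2-{2-[(tert-butyldimethylsilyl)oxy]ethyl}-5-[(4-methoxybenzyl)oxy]pent-2-en-1-ol | OC/C(CCO[Si](C)(C)C(C)(C)C)=C\CCOCc1ccc(OC)cc1 | intermediate
23 | tert-butyl{[(2Z)-2-{2-[(tert-butyldimethylsilyl)oxy]ethyl}-5-[(4-methoxybenzyl)oxy]pent-2-en-1-yl]oxy}diphenylsilane | CC(C)(C)[Si](c1ccccc1)(c1ccccc1)OC/C(CCO[Si](C)(C)C(C)(C)C)=C\CCOCc1ccc(OC)cc1 | intermediate
24 | (3Z)-3-{[(tert-butyldiphenylsilyl)oxy]methyl}-6-[(4-methoxybenzyl)oxy]hex-3-en-1-ol | CC(C)(C)[Si](c1ccccc1)(c1ccccc1)OC/C(CCO)=C\CCOCc1ccc(OC)cc1 | intermediate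
25 | (3Z)-3-{[(tert-butyldiphenylsilyl)oxy]methyl}-6-[(4-methoxybenzyl)oxy]hex-3-enal | CC(C)(C)[Si](c1ccccc1)(c1ccccc1)OC/C(CC=O)=C\CCOCc1ccc(OC)cc1 | intermediate
26 | (4R,5S)-4-[(1R,3Z)-3-{[(tert-butyldiphenylsilyl)oxy]methyl}-1-hydroxy-6-[(4-methoxybenzyl)oxy]hex-3-en-1-yl]-5-[(1Z)-2-iodoprop-1-en-1-yl]-3-methylideneoxolan-2-one | C=C1C(=O)O[C@H](/C=C(/C)I)[C@H]1[C@H](O)C/C(CO[Si](c2ccccc2)(c2ccccc2)C(C)(C)C)=C/CCOCc2ccc(OC)cc2 | intermediate
27 | (S)-2-methylbutanoic acid | CC[C@H](C)C(=O)O | starting material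
28 | (4R,5S)-4-[(1R,3Z)-3-{[(tert-butyldiphenylsilyl)oxy]methyl}-6-[(4-methoxybenzyl)oxy]-1-{[(2S)-2-methylbutanoyl]oxy}hex-3-en-1-yl]-5-[(1Z)-2-iodoprop-1-en-1-yl]-3-methylideneoxolan-2-one | C=C1C(=O)O[C@H](/C=C(/C)I)[C@H]1[C@H](OC(=O)[C@@H](C)CC)C/C(CO[Si](c2ccccc2)(c2ccccc2)C(C)(C)C)=C/CCOCc2ccc(OC)cc2 | intermediate
29 | (4R,5S)-4-[(1R,3Z)-3-(hydroxymethyl)-6-[(4-methoxybenzyl)oxy]-1-{[(2S)-2-methylbutanoyl]oxy}hex-3-en-1-yl]-5-[(1Z)-2-iodoprop-1-en-1-yl]-3-methylideneoxolan-2-one | C=C1C(=O)O[C@H](/C=C(/C)I)[C@H]1[C@H](OC(=O)[C@@H](C)CC)C/C(CO)=C/CCOCc2ccc(OC)cc2 | intermediate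
30 | (4R,5S)-4-[(1R)-2-[(2S,3R)-2-(hydroxymethyl)-3-{2-[(4-methoxybenzyl)oxy]ethyl}oxiran-2-yl]-1-{[(2S)-2-methylbutanoyl]oxy}ethyl]-5-[(1Z)-2-iodoprop-1-en-1-yl]-3-methylideneoxolan-2-one | C=C1C(=O)O[C@H](/C=C(/C)I)[C@H]1[C@H](OC(=O)[C@@H](C)CC)C[C@@]2(CO)O[C@@H]2CCOCc3ccc(OC)cc3 | intermediate
31 | (4R,5S)-4-[(1R)-2-[(2S,3R)-3-{2-[(4-methoxybenzyl)oxy]ethyl}-2-{[(triethylsilyl)oxy]methyl}oxiran-2-yl]-1-{[(2S)-2-methylbutanoyl]oxy}ethyl]-5-[(1Z)-2-iodoprop-1-en-1-yl]-3-methylideneoxolan-2-one | C=C1C(=O)O[C@H](/C=C(/C)I)[C@H]1[C@H](OC(=O)[C@@H](C)CC)C[C@@]2(CO[Si](CC)(CC)CC)O[C@@H]2CCOCc3ccc(OC)cc3 | intermediate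
32 | (4R,5S)-4-[(1R)-2-[(2S,3R)-3-(2-hydroxyethyl)-2-{[(triethylsilyl)oxy]methyl}oxiran-2-yl]-1-{[(2S)-2-methylbutanoyl]oxy}ethyl]-5-[(1Z)-2-iodoprop-1-en-1-yl]-3-methylideneoxolan-2-one | C=C1C(=O)O[C@H](/C=C(/C)I)[C@H]1[C@H](OC(=O)[C@@H](C)CC)C[C@@]2(CO[Si](CC)(CC)CC)O[C@@H]2CCO | intermediate
33 | (4R,5S)-5-[(1Z)-2-iodoprop-1-en-1-yl]-3-methylidene-4-[(1R)-1-{[(2S)-2-methylbutanoyl]oxy}-2-[(2S,3R)-3-(2-oxoethyl)-2-{[(triethylsilyl)oxy]methyl}oxiran-2-yl]ethyl]oxolan-2-one | C=C1C(=O)O[C@H](/C=C(/C)I)[C@H]1[C@H](OC(=O)[C@@H](C)CC)C[C@@]2(CO[Si](CC)(CC)CC)O[C@@H]2CC=O | intermediate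
34 | (1R,4Z,6R,7R,8R,10S)-1,10-epoxy-3-hydroxy-8-{[(2S)-2-methylbutanoyl]oxy}-14-[(triethylsilyl)oxy]germacra-4,11(13)-dien-12,6-olide, both C3 epimers | C=C1C(=O)O[C@@H]2/C=C(/C)C(O)C[C@H]3O[C@]3(CO[Si](CC)(CC)CC)C[C@@H](OC(=O)[C@@H](C)CC)[C@@H]12 | intermediate
35 | (1R,4Z,6R,7R,8R,10S)-1,10-epoxy-8-{[(2S)-2-methylbutanoyl]oxy}-3-oxo-14-[(triethylsilyl)oxy]germacra-4,11(13)-dien-12,6-olide | C=C1C(=O)O[C@@H]2/C=C(/C)C(=O)C[C@H]3O[C@]3(CO[Si](CC)(CC)CC)C[C@@H](OC(=O)[C@@H](C)CC)[C@@H]12 | intermediate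
36 | (1R,3S,4Z,6R,7R,8R,10S)-1,10-epoxy-3-hydroxy-8-{[(2S)-2-methylbutanoyl]oxy}-14-[(triethylsilyl)oxy]germacra-4,11(13)-dien-12,6-olide | C=C1C(=O)O[C@@H]2/C=C(/C)[C@@H](O)C[C@H]3O[C@]3(CO[Si](CC)(CC)CC)C[C@@H](OC(=O)[C@@H](C)CC)[C@@H]12 | intermediate
37 | (1R,3S,4Z,6R,7R,8R,10S)-1,10-epoxy-3,14-dihydroxy-8-{[(2S)-2-methylbutanoyl]oxy}germacra-4,11(13)-dien-12,6-olide | C=C1C(=O)O[C@@H]2/C=C(/C)[C@@H](O)C[C@H]3O[C@]3(CO)C[C@@H](OC(=O)[C@@H](C)CC)[C@@H]12 | target

## Step count and risks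

Total step count: 26. Longest linear sequence: 18 steps (steps 1–5, 7, 8, then 16–26).

The three steps most likely to fail:

**Step 16 (the proposed new coupling).** The ester-bearing allylsilane may be too weak a nucleophile, or the open transition state may not give the syn (8R) carbinol cleanly. The fallback uses only known chemistry, sets out from 11 and 25 and comes back at 28. Alcohol 11 is esterified with commercial 2-(bromomethyl)prop-2-enoic acid (DCC, CH2Cl2) to give the 2-(bromomethyl)acrylate ester F1. Ring-closing metathesis with the same ruthenium catalyst gives the 3-(bromomethyl)butenolide F2. A Barbier reaction of F2 with aldehyde 25 (Zn dust, THF/aq. NH4Cl) goes through the closed chair transition state and gives the 4,5-trans lactone carrying the (8S)-alcohol F3, the C8 epimer of 26. Mitsunobu esterification of F3 with acid 27 (PPh3, diisopropyl azodicarboxylate, toluene) inverts C8 and gives 28.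

**Step 23 (ten-membered ring closure).** The β,γ-epoxy aldehyde 33 may decompose, or the strained ring may close poorly under Ni/Cr conditions. The fallback sets out from 32 and comes back at 35, replacing carbonyl addition by acyl coupling. Alcohol 32 is oxidised (2,2,6,6-tetramethylpiperidin-1-oxyl, PhI(OAc)2, MeCN/H2O) to the carboxylic acid F4. F4 is converted (2,2′-dipyridyl disulfide, PPh3) into the S-pyridin-2-yl thioester F5. F5 is cyclised at 2 mM by a nickel/zirconium-mediated alkenyl iodide–thioester ketone coupling (NiBr2(4,4′-di-tert-butyl-2,2′-bipyridine) cat., Cp2ZrCl2, Zn dust, 1,3-dimethylimidazolidin-2-one), which gives enone 35 directly and bypasses 33 and 34.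

**Step 25 (C3 reduction).** The macrocycle may override the oxazaborolidine, or the β,γ-epoxy ketone may eliminate. The fallback sets out from 33 and comes back at 36, and makes no new compound (F0). C3 is set during ring closure by a ligand-controlled Nozaki–Hiyama–Kishi reaction: CrCl2 pre-complexed with an enantiopure N-[2-(4-isopropyl-4,5-dihydrooxazol-2-yl)-6-methylphenyl]methanesulfonamide ligand and Et3N, NiCl2 (cat.), THF, rt, high dilution. The ligand antipode that puts the alkenyl group on the Re face of the aldehyde is the one used, so the (3S)-alcohol 36 is obtained without passing through 34 and 35.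

## Further compounds

F1 | step 16 | (3S,4Z)-5-iodohexa-1,4-dien-3-yl 2-(bromomethyl)prop-2-enoate | C=C(CBr)C(=O)O[C@@H](C=C)/C=C(/C)I
F2 | step 16 | (5S)-3-(bromomethyl)-5-[(1Z)-2-iodoprop-1-en-1-yl]furan-2(5H)-one | O=C1O[C@@H](C=C1CBr)/C=C(/C)I
F3 | step 16 | (4R,5S)-4-[(1S,3Z)-3-{[(tert-butyldiphenylsilyl)oxy]methyl}-1-hydroxy-6-[(4-methoxybenzyl)oxy]hex-3-en-1-yl]-5-[(1Z)-2-iodoprop-1-en-1-yl]-3-methylideneoxolan-2-one | C=C1C(=O)O[C@H](/C=C(/C)I)[C@H]1[C@@H](O)C/C(CO[Si](c2ccccc2)(c2ccccc2)C(C)(C)C)=C/CCOCc2ccc(OC)cc2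
F4 | step 23 | 2-[(2R,3S)-3-[(2R)-2-[(2S,3R)-2-[(1Z)-2-iodoprop-1-en-1-yl]-4-methylidene-5-oxooxolan-3-yl]-2-{[(2S)-2-methylbutanoyl]oxy}ethyl]-3-{[(triethylsilyl)oxy]methyl}oxiran-2-yl]acetic acid | C=C1C(=O)O[C@H](/C=C(/C)I)[C@H]1[C@H](OC(=O)[C@@H](C)CC)C[C@@]2(CO[Si](CC)(CC)CC)O[C@@H]2CC(=O)O
F5 | step 23 | S-pyridin-2-yl thioester of acid F4 | C=C1C(=O)O[C@H](/C=C(/C)I)[C@H]1[C@H](OC(=O)[C@@H](C)CC)C[C@@]2(CO[Si](CC)(CC)CC)O[C@@H]2CC(=O)Sc3ccccn3
F0 | step 25 | none | none
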